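**Retrosynthetic overview**
1. The target is (−)-pinoresinol (7R,8S,7'R,8'S) carrying an erythro (7''R,8''S) guaiacylglycerol arm on one phenol. The arm is cut at C7''–C8'' (auxiliary-controlled anti-aldol with vanillin acetate) and at ArO–CH2 (mono-alkylation of pinoresinol).
2. Both tetrahydrofuran rings of pinoresinol are closed last and together (C7–O–C9' and C7'–O–C9) by a stereoretentive double O-alkylation.
3. Key disconnection: C8–C8', by oxidative coupling of two ester-enolate α-carbons held on a diisopropylsilylene bridge between the C7 and C7' oxygens. This temporary 7-membered silepane is the first ring formed.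
4. Each half is the (R)-β-hydroxy ester made from O-TBS-vanillin by a catalytic asymmetric acetate aldol.

Assumption: O-TBS-vanillin 1 is bought as a catalogue compound, and the (R,R) antipode of the bisphosphoramide is taken as the Re-face-selective one (if the sense is the reverse, the (S,S) catalyst is used unchanged otherwise).

Numbering used below: C7/C7' benzylic, C8/C8' ring-fusion and C9/C9' OCH2 carbons of the furofuran; C7''–C9'' for the glycerol arm. Ring A is the arm guaiacyl, ring B the ether-linked aryl, ring C the free-phenol aryl of the furofuran.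

**Step 1**
Reactants: 1 4-[(tert-butyldimethylsilyl)oxy]-3-methoxybenzaldehyde; 2 1-[(tert-butyldimethylsilyl)oxy]-1-methoxyethene
Product: 3 methyl (3R)-3-{4-[(tert-butyldimethylsilyl)oxy]-3-methoxyphenyl}-3-hydroxypropanoate
Conditions: SiCl4 (1.1 equiv), (R,R)-Denmark bisphosphoramide [two (R)-N,N'-dimethyl-1,1'-binaphthyl-2,2'-diamine P(=O) units joined by MeN(CH2)5NMe] (5 mol %), CH2Cl2, −78 °C; aq NaHCO3
Reagents that add atoms: none
Why: Lewis-base-activated SiCl4 Mukaiyama acetate aldol (Denmark aldol), in which the chiral trichlorosilyl cation binds the aryl aldehyde and the ketene acetal attacks its Re face, setting C7 as R in ≥90% ee.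

**Step 2**
Reactants: 3 methyl (3R)-3-{4-[(tert-butyldimethylsilyl)oxy]-3-methoxyphenyl}-3-hydroxypropanoate (2 equiv)
Product: 4 bis[(1R)-1-{4-[(tert-butyldimethylsilyl)oxy]-3-methoxyphenyl}-3-methoxy-3-oxopropoxy]di(propan-2-yl)silane
Conditions: iPr2Si(OTf)2 (0.5 equiv), 2,6-lutidine, CH2Cl2, −78 → 0 °C
Reagents that add atoms: di(propan-2-yl)silanediyl bis(trifluoromethanesulfonate), CC(C)[Si](OS(=O)(=O)C(F)(F)F)(OS(=O)(=O)C(F)(F)F)C(C)C
Why: Silyl ether formation (silylene tethering) joins two homochiral alcohols without touching C7, and the minor enantiomer of 3 ends up in the separable R,S-silane, so 4 is obtained essentially enantiopure (Horeau-type amplification).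

**Step 3**
Reactants: 4 bis[(1R)-1-{4-[(tert-butyldimethylsilyl)oxy]-3-methoxyphenyl}-3-methoxy-3-oxopropoxy]di(propan-2-yl)silane
Product: 6 dimethyl (4R,5R,6R,7R)-4,7-bis{4-[(tert-butyldimethylsilyl)oxy]-3-methoxyphenyl}-2,2-di(propan-2-yl)-1,3,2-dioxasilepane-5,6-dicarboxylate, via dilithium bis-enolate 5 (not isolated)
Conditions: lithium diisopropylamide (2.3 equiv), THF, −78 °C; CuCl2 (2.4 equiv, in DMF), −78 → −40 °C
Reagents that add atoms: none
Why: Proposed new method: intramolecular oxidative coupling of a silicon-tethered bis(ester enolate) — CuCl2 (divalent copper) oxidises one enolate to an electrophilic α-ester radical/enolonium equivalent that is captured by the neighbouring enolate carbon, joining two normally nucleophilic α-carbons and closing the silepane; the tether forces bond formation on the face bearing O7 while A(1,3) strain keeps H7 eclipsed with the enolate, so each new centre forms anti to its aryl group (all-trans ring = C7/C8 syn and C8/C8' like, the pinoresinol pattern), and a stray cis ester can be epimerised with DBU to the all-trans diester; closest known reaction types are the CuCl2- or I2-mediated oxidative dimerisation of ester and imide enolates (used for 2,3-dibenzylsuccinate lignan precursors) and silicon-tethered oxidative bis-enolate couplings through a 7-membered transition state.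

**Step 4**
Reactants: 6 dimethyl (4R,5R,6R,7R)-4,7-bis{4-[(tert-butyldimethylsilyl)oxy]-3-methoxyphenyl}-2,2-di(propan-2-yl)-1,3,2-dioxasilepane-5,6-dicarboxylate
Product: 7 [(4R,5S,6S,7R)-4,7-bis{4-[(tert-butyldimethylsilyl)oxy]-3-methoxyphenyl}-2,2-di(propan-2-yl)-1,3,2-dioxasilepane-5,6-diyl]dimethanol
Conditions: iBu2AlH (6 equiv), CH2Cl2, −78 → 0 °C; aq potassium sodium tartrate
Reagents that add atoms: none
Why: Hydride reduction of the two esters to primary alcohols (DIBAL-H reduction) leaves the dialkoxysilane and aryl silyl ethers intact and touches no stereocentre (C5/C6 become S only through the CIP priority change).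

**Step 5**
Reactants: 7 [(4R,5S,6S,7R)-4,7-bis{4-[(tert-butyldimethylsilyl)oxy]-3-methoxyphenyl}-2,2-di(propan-2-yl)-1,3,2-dioxasilepane-5,6-diyl]dimethanol
Product: 9 (−)-pinoresinol [4,4'-[(1R,3aS,4R,6aS)-tetrahydro-1H,3H-furo[3,4-c]furan-1,4-diyl]bis(2-methoxyphenol)], via bis-mesylate 8 (not isolated)
Conditions: MsCl, Et3N, CH2Cl2, 0 °C; aqueous wash, solvent switch; Bu4NF (6 equiv), THF, 0 → 40 °C; aq NH4Cl
Reagents that add atoms: none
Why: Sulfonylation followed by fluoride-triggered desilylative double Williamson etherification (5-exo-tet): fluoride cleaves the silylene and both aryl TBS ethers, each benzylic alkoxide displaces the primary mesylate of the other arm, and because the C7–O and C7'–O bonds are never broken the configuration is retained and the cis-fused furofuran with both aryl groups exo results.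

**Step 6**
Reactants: 9 (−)-pinoresinol; 10 (4S)-4-benzyl-3-(chloroacetyl)-1,3-oxazolidin-2-one (1.0 equiv)
Product: 11 (4S)-4-benzyl-3-[({4-[(1R,3aS,4R,6aS)-4-(4-hydroxy-3-methoxyphenyl)tetrahydro-1H,3H-furo[3,4-c]furan-1-yl]-2-methoxyphenoxy})acetyl]-1,3-oxazolidin-2-one
Conditions: K2CO3 (1.0 equiv), NaI (0.1 equiv), acetone, rt
Reagents that add atoms: none
Why: Williamson ether synthesis (iodide-assisted SN2 at the α-halo imide) on one of the two equivalent phenols of the C2-symmetric bisphenol; the outcome is statistical (about 45% mono-ether, unreacted 9 recycled) and no stereocentre is involved.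

**Step 7**
Reactants: 11 (as named in step 6); 12 4-formyl-2-methoxyphenyl acetate (vanillin acetate, 1.3 equiv)
Product: 14 (4S)-4-benzyl-3-[(2R,3R)-3-(4-acetoxy-3-methoxyphenyl)-3-hydroxy-2-{4-[(1R,3aS,4R,6aS)-4-(4-hydroxy-3-methoxyphenyl)tetrahydro-1H,3H-furo[3,4-c]furan-1-yl]-2-methoxyphenoxy}propanoyl]-1,3-oxazolidin-2-one, via bis-trimethylsilyl adduct 13 (not isolated)
Conditions: MgCl2 (0.3 equiv), Et3N (4 equiv), Me3SiCl (3 equiv), EtOAc, rt; then PPTS, MeOH, 0 °C
Reagents that add atoms: none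
Why: Proposed new method: the magnesium-halide-catalysed anti-aldol of N-acyloxazolidinones (Evans MgCl2/Et3N/Me3SiCl soft enolisation) extended from alkyl to aryloxyacetyl imides — the Mg-chelated Z-enolate adds to the aromatic aldehyde through a boat transition state on the face opposite the benzyl group (the face used in Evans alkylations), giving the 2,3-anti adduct that fixes C8'' and C7''; Me3SiCl silylates the aldolate for turnover and transiently masks the ring C phenol, and the weakly basic aryl ether oxygen should not disturb the imide chelate; the closest known reaction type is the same anti-aldol with propionyl imides and aromatic aldehydes.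

**Step 8**
Reactants: 14 (as named in step 7)
Product: 15 (1R,2S)-1-(4-hydroxy-3-methoxyphenyl)-2-{4-[(1R,3aS,4R,6aS)-4-(4-hydroxy-3-methoxyphenyl)tetrahydro-1H,3H-furo[3,4-c]furan-1-yl]-2-methoxyphenoxy}propane-1,3-diol
Conditions: LiBH4 (6 equiv), THF–MeOH, 0 °C → rt; aq NH4Cl
Reagents that add atoms: none
Why: Reductive cleavage of the N-acyloxazolidinone to the primary alcohol (LiBH4 auxiliary removal) with concomitant reductive loss of the aryl acetate; no stereocentre is touched (C8'' changes from R to S only by CIP priority) and the erythro (7''R,8''S) arm is revealed.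

**Compound list**
1 | 4-[(tert-butyldimethylsilyl)oxy]-3-methoxybenzaldehyde | COc1cc(C=O)ccc1O[Si](C)(C)C(C)(C)C | starting material
2 | 1-[(tert-butyldimethylsilyl)oxy]-1-methoxyethene | COC(=C)O[Si](C)(C)C(C)(C)C | starting material
3 | methyl (3R)-3-{4-[(tert-butyldimethylsilyl)oxy]-3-methoxyphenyl}-3-hydroxypropanoate | COC(=O)C[C@@H](O)c1ccc(O[Si](C)(C)C(C)(C)C)c(OC)c1 | intermediate
4 | bis[(1R)-1-{4-[(tert-butyldimethylsilyl)oxy]-3-methoxyphenyl}-3-methoxy-3-oxopropoxy]di(propan-2-yl)silane | COC(=O)C[C@@H](O[Si](C(C)C)(C(C)C)O[C@H](CC(=O)OC)c1ccc(O[Si](C)(C)C(C)(C)C)c(OC)c1)c1ccc(O[Si](C)(C)C(C)(C)C)c(OC)c1 | intermediate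
5 | dilithium bis(ester enolate) of 4 (enolate geometry not specified) | COC(O[Li])=C[C@@H](O[Si](C(C)C)(C(C)C)O[C@H](C=C(O[Li])OC)c1ccc(O[Si](C)(C)C(C)(C)C)c(OC)c1)c1ccc(O[Si](C)(C)C(C)(C)C)c(OC)c1 | intermediate
6 | dimethyl (4R,5R,6R,7R)-4,7-bis{4-[(tert-butyldimethylsilyl)oxy]-3-methoxyphenyl}-2,2-di(propan-2-yl)-1,3,2-dioxasilepane-5,6-dicarboxylate | CC(C)[Si]1(C(C)C)O[C@@H](c2ccc(O[Si](C)(C)C(C)(C)C)c(OC)c2)[C@H](C(=O)OC)[C@@H](C(=O)OC)[C@H](c2ccc(O[Si](C)(C)C(C)(C)C)c(OC)c2)O1 | intermediate
7 | [(4R,5S,6S,7R)-4,7-bis{4-[(tert-butyldimethylsilyl)oxy]-3-methoxyphenyl}-2,2-di(propan-2-yl)-1,3,2-dioxasilepane-5,6-diyl]dimethanol | CC(C)[Si]1(C(C)C)O[C@@H](c2ccc(O[Si](C)(C)C(C)(C)C)c(OC)c2)[C@H](CO)[C@@H](CO)[C@H](c2ccc(O[Si](C)(C)C(C)(C)C)c(OC)c2)O1 | intermediate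
8 | bis(methanesulfonate) of 7 | CC(C)[Si]1(C(C)C)O[C@@H](c2ccc(O[Si](C)(C)C(C)(C)C)c(OC)c2)[C@H](COS(C)(=O)=O)[C@@H](COS(C)(=O)=O)[C@H](c2ccc(O[Si](C)(C)C(C)(C)C)c(OC)c2)O1 | intermediate
9 | (−)-pinoresinol | COc1cc([C@@H]2OC[C@@H]3[C@H]2CO[C@H]3c2ccc(O)c(OC)c2)ccc1O | intermediate
10 | (4S)-4-benzyl-3-(chloroacetyl)-1,3-oxazolidin-2-one | O=C(CCl)N1[C@@H](Cc2ccccc2)COC1=O | starting material
11 | pinoresinol mono-[(4S)-4-benzyl-2-oxo-oxazolidin-3-yl]carbonylmethyl ether | COc1cc([C@@H]2OC[C@@H]3[C@H]2CO[C@H]3c2ccc(O)c(OC)c2)ccc1OCC(=O)N1[C@@H](Cc2ccccc2)COC1=O | intermediate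
12 | 4-formyl-2-methoxyphenyl acetate | CC(=O)Oc1ccc(C=O)cc1OC | starting material
13 | bis-trimethylsilyl derivative of 14 (C7''-OSiMe3 and ring C OSiMe3) | CC(=O)Oc1ccc([C@@H](O[Si](C)(C)C)[C@H](C(=O)N2[C@@H](Cc3ccccc3)COC2=O)Oc2ccc([C@@H]3OC[C@@H]4[C@H]3CO[C@H]4c3ccc(O[Si](C)(C)C)c(OC)c3)cc2OC)cc1OC | intermediate
14 | (2R,3R)-anti-aldol imide | CC(=O)Oc1ccc([C@@H](O)[C@H](C(=O)N2[C@@H](Cc3ccccc3)COC2=O)Oc2ccc([C@@H]3OC[C@@H]4[C@H]3CO[C@H]4c3ccc(O)c(OC)c3)cc2OC)cc1OC | intermediate
15 | CNP0172915.1, erythro-(7''R,8''S)-guaiacylglycerol 8''-O-4 ether of (−)-pinoresinol | COc1cc([C@@H](O)[C@H](CO)Oc2ccc([C@@H]3OC[C@@H]4[C@H]3CO[C@H]4c3ccc(O)c(OC)c3)cc2OC)ccc1O | target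

**Totals**
Total step count: 8. Longest linear sequence: 8 (1 → 3 → 4 → 6 → 7 → 9 → 11 → 14 → 15).

**Steps most likely to fail, with fallbacks**

Step 3 (tethered oxidative coupling; unprecedented ring closure and diastereocontrol). The fallback sets out from 4 and comes back at 6, replacing the one-pot oxidation by a stepwise polar ring closure. Compound 4 is deprotonated once (LiN(SiMe3)2, 1.0 equiv, THF, −78 °C) and quenched with N-bromosuccinimide to give the mono-α-bromo diester F1 (2-bromo epimers; unreacted 4 is recycled). KN(SiMe3)2 then generates the remaining ester enolate, which closes the silepane by intramolecular SN2 alkylation of the α-bromo ester. A short DBU treatment epimerises the ester-bearing centres to the all-trans diester 6.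

Step 5 (one-pot mesylation, desilylation and double cyclisation; phenoxide, fluoride and alkoxide compete for the mesylates). The fallback sets out from 7 and comes back at 9 by unmasking before sulfonylation. HF·pyridine in THF removes only the silylene and gives the tetraol F2 with both aryl silyl ethers intact. MsCl in pyridine at 0 °C then sulfonylates the primary hydroxyls and the benzylic hydroxyls close both rings in the same pot to give bis-TBS pinoresinol F3. Buffered Bu4NF/AcOH finally releases 9.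

Step 7 (anti-aldol on a new substrate class; sense and level of induction unproven). The fallback sets out from 9 and comes back at 15, using a syn-aldol followed by inversion. Compound 9 is mono-alkylated as in step 6 with (4R)-4-benzyl-3-(chloroacetyl)-1,3-oxazolidin-2-one to give the enantiomeric-auxiliary imide F4. An Evans boron syn-aldol (Bu2BOTf, iPr2NEt, one extra equivalent for the ring C phenol, then 12) gives the (2R,3S) syn adduct F5, which already has the correct C8''. Mitsunobu inversion at C7'' with 4-nitrobenzoic acid, PPh3 and DIAD gives the (2R,3R) 4-nitrobenzoate F6. LiBH4 then removes the auxiliary, the nitrobenzoate and the acetate together to give 15.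

**Further compounds**
F1 | step 3 | mono-α-bromo derivative of 4 (2-bromo epimers) | COC(=O)C(Br)[C@@H](O[Si](C(C)C)(C(C)C)O[C@H](CC(=O)OC)c1ccc(O[Si](C)(C)C(C)(C)C)c(OC)c1)c1ccc(O[Si](C)(C)C(C)(C)C)c(OC)c1
F2 | step 5 | (1R,2S,3S,4R)-1,4-bis{4-[(tert-butyldimethylsilyl)oxy]-3-methoxyphenyl}-2,3-bis(hydroxymethyl)butane-1,4-diol | O[C@@H](c1ccc(O[Si](C)(C)C(C)(C)C)c(OC)c1)[C@H](CO)[C@@H](CO)[C@@H](O)c1ccc(O[Si](C)(C)C(C)(C)C)c(OC)c1
F3 | step 5 | (−)-pinoresinol bis(tert-butyldimethylsilyl) ether | COc1cc([C@@H]2OC[C@@H]3[C@H]2CO[C@H]3c2ccc(O[Si](C)(C)C(C)(C)C)c(OC)c2)ccc1O[Si](C)(C)C(C)(C)C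
F4 | step 7 | pinoresinol mono-[(4R)-4-benzyl-2-oxo-oxazolidin-3-yl]carbonylmethyl ether | COc1cc([C@@H]2OC[C@@H]3[C@H]2CO[C@H]3c2ccc(O)c(OC)c2)ccc1OCC(=O)N1[C@H](Cc2ccccc2)COC1=O
F5 | step 7 | (4R)-auxiliary (2R,3S)-syn-aldol imide | CC(=O)Oc1ccc([C@H](O)[C@H](C(=O)N2[C@H](Cc3ccccc3)COC2=O)Oc2ccc([C@@H]3OC[C@@H]4[C@H]3CO[C@H]4c3ccc(O)c(OC)c3)cc2OC)cc1OC
F6 | step 7 | (4R)-auxiliary (2R,3R)-3-O-(4-nitrobenzoyl) imide | CC(=O)Oc1ccc([C@@H](OC(=O)c2ccc(cc2)[N+](=O)[O-])[C@H](C(=O)N2[C@H](Cc3ccccc3)COC2=O)Oc2ccc([C@@H]3OC[C@@H]4[C@H]3CO[C@H]4c3ccc(O)c(OC)c3)cc2OC)cc1OC
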